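A day is my unit, and what I carry is the share of this flask's charge that a day of stirring clears between the peak readings of the two earlier runs.

| flask | solid substrate | protic impurity | remark | time |
|---|---|---|---|---|
| alpha | 0.13 M | 4 mM | run made earlier |  |
| epsilon | 0.30 M | 4 mM | run made earlier |  |
| flask | 0.20 M | 4.00 mM |  | 15 d |

- alpha (time / d: target / %): 0.625: 14.1; 1.25: 22.0; 2.50: 19.9; 5.00: 13.5; 10.0: 11.7; 20.0: 12.8
- epsilon (time / d: target / %): 0.625: 5.3; 1.25: 9.9; 2.50: 14.5; 5.00: 19.5; 10.0: 13.6; 20.0: 13.6

(scatter of a reading: 0.5 percentage points)

- solid substrate is a solid; its amount is given per volume of the solution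
- at the start none of the solid substrate is in solution
- a reading or a percentage of target counts all its forms, free or not

1. when, up to 15 d, the flask holds most target
2. the amount of target, in percent of the solid substrate charged, at that time

1. The lean extreme is alpha. It holds 0.650 of the flask's charge, and its highest reading stands at 1.25 d.
2. The heavy extreme is epsilon. It holds 1.50 of that charge, and its highest reading stands later, at 5.00 d.
3. The flask's charge is more than alpha's and less than epsilon's, so I place its peak between those times.
4. I take each of those peak readings to mark the end of the solid and freeze the pace between them. Extra charge over extra days gives 0.227 d⁻¹: this is the clearing pace, read from the readings, the share of the flask's charge that goes per day between those two times.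
5. The flask stands 0.350 of a charge past alpha, so my own reckoning puts its peak at 2.79 d.
6. For the flask, the height taken by charge between the same two readings is 21.0%. I treat this as a low guess, since a peak can fall between readings.
7. The forecast gives 3.8 d and 26%, on the same turn: “Target falls once the solid is gone”. Its time is later than mine, and its amount is above my low guess.

    starting material ⇌ isomer of the product (K = 6.70, k = 5.80 × 10⁻⁴ min⁻¹)
    starting material + target ⇌ idle adduct, settled at all times (K = 11.0 M⁻¹)
    starting material ⇌ target (K = 1.00, k = 0.00590 min⁻¹)
    starting material + protic impurity → quenched substrate (k = 1.00 M⁻¹ min⁻¹)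
    target ⇌ isomer of the product (k = 8.20 × 10⁻⁴ min⁻¹)
    solid substrate ⇌ starting material, rate k6*(cs6 - [starting material]) while solid is left; crystals form when [starting material] > cs6 (solubility = 0.130 M, k = 4.90 × 10⁻⁴ min⁻¹)

The flask peaks at 2.74 d with 24.3%. Its solid substrate stands at 41.3% at 1.50 d and at 0% at 2.74 d. The clearing pace put the peak at 2.79 d, close to that time. For the neighbour charged with 0.50 M, the same pace puts the end of the solid at 9.41 d, before 15 d, and that neighbour holds 0% solid substrate at 15.0 d.

The runs were computed for substances that don't exist; the scatter is artificial.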